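## The problem

Compound 20 is 3,5,6,7,8,2',4'-heptamethoxyflavone. In flavone numbering, ring A is the benzo ring C4a–C8a, ring C is the pyranone O1–C4 and ring B is the 2-aryl group C1'–C6'. It has no stereocentre, so the task is regiochemical: seven oxygens must be placed and the C–C bonds made without damaging them. Ring A is fully substituted, ring C carries a 3-methoxy group, and ring B is attached through C1' next to the 2'-methoxy group, so C2–C1' is an ortho-hindered aryl–heteroaryl bond. The sensitive points are the methyl ethers, above all 5-OMe peri to the C4 carbonyl, which strong Lewis acids such as BCl3 or AlCl3 cleave. The electron-rich ring A phenols met on the way oxidise easily to quinones. C2 of a chromone is a vinylogous ester carbon that hard nucleophiles and secondary amines attack with ring opening. The feature that makes the key step possible is the 1,3-relationship of the ring B oxygens at C2' and C4', ortho and para to C1'. This is the pattern a 1,1-dialkoxy-3-siloxybuta-1,3-diene writes onto an alkyne. C2 is also the β-carbon of the C4 enone, so an ethynyl group at C2 is polarised like a vinylogous ynone with an electrophilic terminal carbon.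

## Retrosynthesis

**20 ⇒ 19.** The O–CH3 bond at C4' is cut. This oxygen is the one the ring B construction delivers as a silyl ether, so the free phenol 19 is the natural penultimate compound. The forward step only has to methylate the single hydroxyl group of 19.

**19 ⇒ 14 + 16.** The bonds C1'–C2' and C5'–C6' are cut, removing ring B as a whole. The neighbouring cut, C2–C1', would join a ready-made 2,4-dimethoxyphenyl unit by cross-coupling and is shorter; it is kept as the fallback. The ring construction is preferred because it gives the two ring B oxygens differentiated (2'-OMe, 4'-OH) and places them by the polarity of the partners alone. Other two-bond cuts of ring B would need dienes or alkynes that are harder to reach. The precursors are much simpler: 14 is a bicyclic ethynylchromone that already holds five of the seven methoxy groups, and 16 is a one-step diene. The forward reaction needs the alkyne of 14, not the tetrasubstituted C2=C3, to act as the dienophile. The CH2 terminus of 16 must bond to the terminal alkyne carbon, and the adduct must aromatise by loss of methanol.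

**16 ⇒ 15.** The O–Si bond is cut, leading to the vinylogous carbonate 15. The forward step is enol silylation of a methyl ketone.

**14 ⇒ 13 ⇒ 11 + 12.** The C–Si bond and then the C2–C(sp) bond are cut. An sp2–sp coupling at C2 is preferred to carrying an alkynyl ketone through the chromone ring closure, where the triple bond would compete as an acceptor. The forward steps are a Sonogashira coupling of iodide 11 with 12 and a desilylation mild enough for a conjugated terminal alkyne.

**11 ⇒ 9.** The C2–I bond is cut. C2–H is the only C–H on the bicyclic core of 9, so metalation needs no regiocontrol. It does need a base that deprotonates C2 without adding to it.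

**9 ⇒ 7.** The O1–C2 and C2–C3 bonds are cut, and C2 becomes a one-carbon formyl equivalent. The α-methoxy ketone 7 already carries the C3 oxygen at the right oxidation level, so no later oxidation of ring C is needed. The forward step is an enaminone annulation.

**7 ⇒ 4 + 5.** The aryl–acyl bond is cut. Phenol 4 has a single free ring position, ortho to the hydroxyl group, so the acylation cannot give regioisomers. It does need a Lewis acid that spares the methyl ethers.

**4 ⇒ 1.** The C–O bond of the phenol is cut. The two ring hydrogens of 1 are equivalent by symmetry, so ortho-lithiation, borylation and oxidation give one phenol.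

## Roads not taken

**Alternative 1:** The C3–C4 bond is cut, leading back to the dialdehyde A1.
- **Forward step:** an intramolecular crossed benzoin reaction under thiazolium carbene catalysis closes ring C as the trans-3-hydroxychromanone A2. Dehydrogenation then gives flavonol A3, and O-methylation gives 20.
- **Merits:** ring C forms under mild organocatalysis with the C3 oxygen already in place.
- **Weak points:** the ring A aldehyde, which must become the acyl anion donor, is di-ortho-substituted and very electron-rich. The aliphatic aldehyde forms the carbene adduct more readily, which would reverse the sense of addition. An α-aryloxy aldehyde can also expel its aryloxide from the carbene adduct and split the molecule. Two stereocentres are made only to be destroyed, and two further steps follow the ring closure. A1 itself needs a multistep synthesis from a hexasubstituted salicylaldehyde.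
- **Comparison:** the chosen plan is not shorter in its front end, but its ring-forming steps have no competing donor/acceptor roles and carry no redundant stereochemistry.

**Alternative 2:** The C4a–C4, C3–C4 and O1–C2 bonds are cut.
- **Forward step:** iodophenol A4, arylacetylene A5 and carbon monoxide A6 combine under PdCl2(PPh3)2 catalysis in a carbonylative coupling–cyclisation to give flavone A7. C3 is then hydroxylated to flavonol A3, which is methylated to 20.
- **Merits:** this is the most convergent road. Both aromatic rings arrive with their oxygens, ring C forms in one step, and the route is about five to six steps, clearly shorter than the chosen nine.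
- **Weak points:** A7 lacks the C3 oxygen, so an oxidation must be run late on a hexamethoxyflavone whose ring A is itself easily oxidised. The ring closure can go through endo or exo attack of the phenol oxygen on the triple bond. A4 is a hindered, oxidation-prone iodophenol, and the step needs pressurised CO.
- **Comparison:** this road is better in step count and convergence. The chosen plan sets against it that the 3-methoxy group is bought with 5 and never made by oxidation, and that neither ring closure has a regiochemical alternative.

**Alternative 3:** Ring A is cut at C8–C8a and C4a–C5 and traced to dimethyl squarate A8.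
- **Forward step:** the lithio derivative made from bromopyranone A9 adds to A8 to give the 4-hydroxycyclobutenone A10. Thermolysis opens A10 to a dienylketene that closes onto the pyranone CH carbon (C8–C8a) and tautomerises to hydroquinone A11. Double O-methylation gives 20.
- **Merits:** the four contiguous ring A oxygens are set without ambiguity from a cheap C4 unit, and no oxidation-prone tetramethoxyphenol is handled.
- **Weak points:** A9 is a 2-aryl-3-methoxypyranone that costs about as many steps as a chromone. Its lithio derivative must add to A8 faster than to its own pyranone carbonyl. A11 is an air-sensitive hydroquinone whose chelated 5-OH is slow to methylate.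
- **Comparison:** this road builds the ring that is commercially available fully oxygenated (1) and is longer. In fairness, the chosen plan also builds a ring (ring B) that could be bought. It justifies this by the short, regiochemically determined diene synthesis and the differentiated phenol 19, whereas the squarate road ends in two extra methylations.

Key step: step 8

Assumption: 4,4-dimethoxybut-3-en-2-one (15) is taken as a purchasable vinylogous carbonate building block.

## Route

Step 1
Reactants: 1 1,2,3,4-tetramethoxybenzene
Product: 4 2,3,4,5-tetramethoxyphenol, via 2,3,4,5-tetramethoxyphenyllithium 2 (not isolated), via dimethyl arylboronate 3 (not isolated)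
Conditions: n-BuLi, TMEDA, THF, 0 °C → 25 °C; B(OMe)3, −78 °C → 25 °C; 30% H2O2, AcOH, 0 °C
Reagents that add atoms: hydrogen peroxide, OO
Why: Directed ortho-lithiation next to a methoxy group (the two ring hydrogens are equivalent), borylation and oxidative boron-to-oxygen aryl migration are standard for polymethoxybenzenes; buffered peroxide at 0 °C should limit over-oxidation of the electron-rich phenol.

Step 2
Reactants: 4 2,3,4,5-tetramethoxyphenol; 5 methoxyacetyl chloride
Product: 7 1-(2-hydroxy-3,4,5,6-tetramethoxyphenyl)-2-methoxyethan-1-one, via difluoroboron chelate 6 (not isolated)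
Conditions: BF3·OEt2, ClCH2CH2Cl, 0 → 60 °C; then MeOH–H2O, 60 °C
Reagents that add atoms: none
Why: Friedel–Crafts ortho-acylation of a phenol at its only free position, which is activated by the ortho OH and by ortho and para methoxy groups; BF3 should hold the product as chelate 6, which blocks further reaction, and is not expected to cleave aryl methyl ethers at this temperature.

Step 3
Reactants: 7 1-(2-hydroxy-3,4,5,6-tetramethoxyphenyl)-2-methoxyethan-1-one
Product: 9 3,5,6,7,8-pentamethoxy-4H-chromen-4-one, via enaminone 8 (not isolated)
Conditions: Me2NCH(OMe)2, toluene, 100 °C; then conc. HCl, CH2Cl2, 25 °C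
Reagents that add atoms: N,N-dimethylformamide dimethyl acetal, COC(OC)N(C)C
Why: Enaminone formation at the α-CH2, then acid-promoted conjugate addition of the phenol and loss of dimethylamine, is the standard one-carbon chromone annulation; the α-methoxy group becomes 3-OMe.

Step 4
Reactants: 9 3,5,6,7,8-pentamethoxy-4H-chromen-4-one
Product: 11 2-iodo-3,5,6,7,8-pentamethoxy-4H-chromen-4-one, via chromon-2-ylzinc chloride 10 (not isolated)
Conditions: TMPZnCl·LiCl, THF, 25 °C; then I2, THF, 0 → 25 °C
Reagents that add atoms: iodine, [I][I]
Why: Directed zincation and iodolysis; C2–H is the only C–H of the bicyclic core and is acidified by O1, and the hindered zinc amide is known to metalate chromones at C2 without ring opening.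

Step 5
Reactants: 11 2-iodo-3,5,6,7,8-pentamethoxy-4H-chromen-4-one; 12 trimethylsilylacetylene
Product: 13 3,5,6,7,8-pentamethoxy-2-[(trimethylsilyl)ethynyl]-4H-chromen-4-one
Conditions: PdCl2(PPh3)2 (cat.), CuI (cat.), Et3N, THF, 25 °C
Reagents that add atoms: none
Why: Sonogashira coupling; the 2-iodochromone is a vinylogous acyl iodide and should add readily to zerovalent palladium, and a tertiary amine is used because secondary amines add to C2.

Step 6
Reactants: 13 3,5,6,7,8-pentamethoxy-2-[(trimethylsilyl)ethynyl]-4H-chromen-4-one
Product: 14 2-ethynyl-3,5,6,7,8-pentamethoxy-4H-chromen-4-one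
Conditions: TBAF, AcOH, THF, −20 → 0 °C
Reagents that add atoms: none
Why: Fluoride-induced C(sp)–Si cleavage; the acetic acid buffer protonates the acetylide at once and should suppress conjugate addition to the activated alkyne.

Step 7
Reactants: 15 4,4-dimethoxybut-3-en-2-one
Product: 16 1,1-dimethoxy-3-(trimethylsilyloxy)buta-1,3-diene
Conditions: TMSCl, Et3N, ZnCl2 (cat.), toluene, 40 °C; filtration, distillation
Reagents that add atoms: chlorotrimethylsilane, C[Si](C)(C)Cl
Why: Soft enolisation and O-silylation of the methyl ketone is the standard way to 1-alkoxy-3-siloxydienes; the diene is distilled and used at once.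

Step 8
Reactants: 14 2-ethynyl-3,5,6,7,8-pentamethoxy-4H-chromen-4-one; 16 1,1-dimethoxy-3-(trimethylsilyloxy)buta-1,3-diene
Product: 19 2-(4-hydroxy-2-methoxyphenyl)-3,5,6,7,8-pentamethoxy-4H-chromen-4-one, via cyclohexadiene cycloadduct 17 (not isolated), via aryl trimethylsilyl ether 18 (not isolated)
Conditions: 16 (3 equiv), toluene, 110 °C, sealed tube; then 1 M HCl, THF, 25 °C
Reagents that add atoms: none
Why: Proposed new method: Diels–Alder benzannulation of a ketene-acetal siloxydiene with an alkyne activated only vinylogously, through C2=C3 of the chromone, by the C4 carbonyl; the closest known reaction type is the cycloaddition of 16 with acetylenic ketones and esters followed by loss of methanol to give resorcinol monomethyl ethers. The HOMO of 16 is largest at its CH2 terminus and the LUMO of the ynenone 14 at the terminal alkyne carbon, so an asynchronous (4+2) addition should join CH2 to the alkyne CH (C5'–C6') and the C(OMe)2 terminus to the inner alkyne carbon (C1'–C2'). Ring B closes in this one intermolecular cycloaddition, both ring bonds forming suprafacially on diene and dienophile; a stepwise Michael addition and ring closure would lead to the same adduct 17. Adduct 17 is a 1,4-cyclohexadiene with a doubly allylic ketal, which should ionise easily and lose methanol together with a C5' hydrogen to give the aromatic silyl ether 18; dilute acid then frees phenol 19. No stereocentre is formed. The step needs regioselectivity (2'-OMe and 4'-OH, no 6'-oxygen) and chemoselectivity (alkyne, not C2=C3); the first should follow from the polarisation of the ynenone, the second from the tetrasubstituted, donor-substituted and hindered C2=C3 bond. Excess diene and heat are meant to offset the weaker activation compared with a true ynone.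

Step 9
Reactants: 19 2-(4-hydroxy-2-methoxyphenyl)-3,5,6,7,8-pentamethoxy-4H-chromen-4-one
Product: 20 2-(2,4-dimethoxyphenyl)-3,5,6,7,8-pentamethoxy-4H-chromen-4-one
Conditions: Me2SO4, K2CO3, acetone, reflux
Reagents that add atoms: dimethyl sulfate, COS(=O)(=O)OC
Why: Williamson O-methylation of the only free phenol; the chromone and the aryl methyl ethers are inert to K2CO3 in acetone.

## Compound list

1 | 1,2,3,4-tetramethoxybenzene | COc1ccc(OC)c(OC)c1OC | starting material
2 | (2,3,4,5-tetramethoxyphenyl)lithium | [Li]c1cc(OC)c(OC)c(OC)c1OC | intermediate
3 | dimethyl (2,3,4,5-tetramethoxyphenyl)boronate | COB(OC)c1cc(OC)c(OC)c(OC)c1OC | intermediate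
4 | 2,3,4,5-tetramethoxyphenol | Oc1cc(OC)c(OC)c(OC)c1OC | intermediate
5 | methoxyacetyl chloride | COCC(=O)Cl | starting material
6 | difluoroboron chelate of 7 (2,2-difluoro-5,6,7,8-tetramethoxy-4-(methoxymethyl)-1,3,2-benzodioxaborinine, O→B chelate) | COCC1=[O+][B-](F)(F)Oc2c(OC)c(OC)c(OC)c(OC)c12 | intermediate
7 | 1-(2-hydroxy-3,4,5,6-tetramethoxyphenyl)-2-methoxyethan-1-one | COCC(=O)c1c(O)c(OC)c(OC)c(OC)c1OC | intermediate
8 | (Z)-3-(dimethylamino)-1-(2-hydroxy-3,4,5,6-tetramethoxyphenyl)-2-methoxyprop-2-en-1-one (geometry assumed; it does not affect the outcome) | CN(C)/C=C(\OC)C(=O)c1c(O)c(OC)c(OC)c(OC)c1OC | intermediate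
9 | 3,5,6,7,8-pentamethoxy-4H-chromen-4-one | COc1coc2c(OC)c(OC)c(OC)c(OC)c2c1=O | intermediate
10 | chloro(3,5,6,7,8-pentamethoxy-4-oxo-4H-chromen-2-yl)zinc | Cl[Zn]c1oc2c(OC)c(OC)c(OC)c(OC)c2c(=O)c1OC | intermediate
11 | 2-iodo-3,5,6,7,8-pentamethoxy-4H-chromen-4-one | COc1c(I)oc2c(OC)c(OC)c(OC)c(OC)c2c1=O | intermediate
12 | trimethylsilylacetylene | C#C[Si](C)(C)C | starting material
13 | 3,5,6,7,8-pentamethoxy-2-[(trimethylsilyl)ethynyl]-4H-chromen-4-one | COc1c(C#C[Si](C)(C)C)oc2c(OC)c(OC)c(OC)c(OC)c2c1=O | intermediate
14 | 2-ethynyl-3,5,6,7,8-pentamethoxy-4H-chromen-4-one | C#Cc1oc2c(OC)c(OC)c(OC)c(OC)c2c(=O)c1OC | intermediate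
15 | 4,4-dimethoxybut-3-en-2-one | CC(=O)C=C(OC)OC | starting material
16 | 1,1-dimethoxy-3-(trimethylsilyloxy)buta-1,3-diene | COC(OC)=CC(=C)O[Si](C)(C)C | intermediate
17 | 2-[6,6-dimethoxy-4-(trimethylsilyloxy)cyclohexa-1,4-dien-1-yl]-3,5,6,7,8-pentamethoxy-4H-chromen-4-one | COC1(OC)C=C(O[Si](C)(C)C)CC=C1c1oc2c(OC)c(OC)c(OC)c(OC)c2c(=O)c1OC | intermediate
18 | 3,5,6,7,8-pentamethoxy-2-[2-methoxy-4-(trimethylsilyloxy)phenyl]-4H-chromen-4-one | COc1cc(O[Si](C)(C)C)ccc1-c1oc2c(OC)c(OC)c(OC)c(OC)c2c(=O)c1OC | intermediate
19 | 2-(4-hydroxy-2-methoxyphenyl)-3,5,6,7,8-pentamethoxy-4H-chromen-4-one | COc1cc(O)ccc1-c1oc2c(OC)c(OC)c(OC)c(OC)c2c(=O)c1OC | intermediate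
20 | 2-(2,4-dimethoxyphenyl)-3,5,6,7,8-pentamethoxy-4H-chromen-4-one | COc1ccc(-c2oc3c(OC)c(OC)c(OC)c(OC)c3c(=O)c2OC)c(OC)c1 | target

## Step count and least certain steps

Total step count: 9. Longest linear sequence: 8 steps (steps 1–6, 8 and 9); step 7 is a one-step branch.

**Step 8 (key step, proposed new method).** The cycloaddition may be too slow on a dienophile that is activated only through the chromone double bond and is deactivated by the 3-methoxy donor. Thermal decomposition or hydrolysis of the diene, or its addition as a nucleophile at C2 of the chromone, could then outrun ring formation. The fallback gives up the ring construction and makes the C2–C1' bond directly. It sets out from 9, which is zincated to 10 as in step 4 and coupled with 1-iodo-2,4-dimethoxybenzene in a Negishi reaction (Pd(PPh3)4, THF, 50 °C). It returns to the route at 20 and makes no new compound (F0).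

**Step 6.** The freed terminal alkyne is a 1,6-acceptor. Fluoride-derived nucleophiles may add to it, or it may oligomerise under base during desilylation and concentration. The fallback avoids the silyl group altogether. It sets out from 11, which is coupled with tributyl(ethynyl)stannane in a Stille reaction (Pd(PPh3)4, toluene, 80 °C) under neutral conditions. It returns at 14 and makes no new compound (F0).

**Step 4.** Metalation may be incomplete, or the amide base may add to C2 and open the pyranone ring. The fallback builds the C2 carbon substituent during ring closure and sets out from 7.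
- Kostanecki–Robinson condensation (acetic anhydride, NaOAc, 170 °C) should give 3,5,6,7,8-pentamethoxy-2-methyl-4H-chromen-4-one F1.
- SeO2 oxidation of the activated methyl group (dioxane, reflux) should give 3,5,6,7,8-pentamethoxy-4-oxo-4H-chromene-2-carbaldehyde F2.
- Ohira–Bestmann homologation (dimethyl (1-diazo-2-oxopropyl)phosphonate, K2CO3, MeOH, 0 °C) returns to the route at 14.

**Step 2.** Acylation may stop at the phenol oxygen without transfer to carbon, or the Lewis acid may remove the methyl group ortho to the new carbonyl. The fallback replaces the electrophilic acylation by directed metalation and sets out from 4.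
- Protection with chloromethyl methyl ether and i-Pr2NEt gives 1,2,3,4-tetramethoxy-5-(methoxymethoxy)benzene F3.
- Ortho-lithiation at the single ring C–H (n-BuLi, THF, −78 → 0 °C) and acylation with N-methoxy-N-methyl-2-methoxyacetamide give 2-methoxy-1-[2,3,4,5-tetramethoxy-6-(methoxymethoxy)phenyl]ethan-1-one F4.
- HCl in MeOH removes the acetal and returns to the route at 7.

## Further compounds

F0 | step 8 | none | none
F0 | step 6 | none | none
F1 | step 4 | 3,5,6,7,8-pentamethoxy-2-methyl-4H-chromen-4-one | COc1c(C)oc2c(OC)c(OC)c(OC)c(OC)c2c1=O
F2 | step 4 | 3,5,6,7,8-pentamethoxy-4-oxo-4H-chromene-2-carbaldehyde | COc1c(C=O)oc2c(OC)c(OC)c(OC)c(OC)c2c1=O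
F3 | step 2 | 1,2,3,4-tetramethoxy-5-(methoxymethoxy)benzene | COCOc1cc(OC)c(OC)c(OC)c1OC
F4 | step 2 | 2-methoxy-1-[2,3,4,5-tetramethoxy-6-(methoxymethoxy)phenyl]ethan-1-one | COCOc1c(C(=O)COC)c(OC)c(OC)c(OC)c1OC
A1 | alternative 1 | 2-[1-(2,4-dimethoxyphenyl)-2-oxoethoxy]-3,4,5,6-tetramethoxybenzaldehyde (racemic) | COc1ccc(C(C=O)Oc2c(C=O)c(OC)c(OC)c(OC)c2OC)c(OC)c1
A2 | alternative 1 | trans-2-(2,4-dimethoxyphenyl)-3-hydroxy-5,6,7,8-tetramethoxychroman-4-one (racemic, one enantiomer drawn) | COc1ccc([C@H]2Oc3c(OC)c(OC)c(OC)c(OC)c3C(=O)[C@@H]2O)c(OC)c1
A3 | alternative 1 | 2-(2,4-dimethoxyphenyl)-3-hydroxy-5,6,7,8-tetramethoxy-4H-chromen-4-one | COc1ccc(-c2oc3c(OC)c(OC)c(OC)c(OC)c3c(=O)c2O)c(OC)c1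
A4 | alternative 2 | 2-iodo-3,4,5,6-tetramethoxyphenol | Oc1c(I)c(OC)c(OC)c(OC)c1OC
A5 | alternative 2 | 1-ethynyl-2,4-dimethoxybenzene | C#Cc1ccc(OC)cc1OC
A6 | alternative 2 | carbon monoxide | [C-]#[O+]
A7 | alternative 2 | 2-(2,4-dimethoxyphenyl)-5,6,7,8-tetramethoxy-4H-chromen-4-one | COc1ccc(-c2cc(=O)c3c(OC)c(OC)c(OC)c(OC)c3o2)c(OC)c1
A8 | alternative 3 | dimethyl squarate (3,4-dimethoxycyclobut-3-ene-1,2-dione) | COC1=C(OC)C(=O)C1=O
A9 | alternative 3 | 5-bromo-2-(2,4-dimethoxyphenyl)-3-methoxy-4H-pyran-4-one | COc1ccc(-c2occ(Br)c(=O)c2OC)c(OC)c1
A10 | alternative 3 | 4-[6-(2,4-dimethoxyphenyl)-5-methoxy-4-oxo-4H-pyran-3-yl]-4-hydroxy-2,3-dimethoxycyclobut-2-en-1-one (racemic) | COC1=C(OC)C(O)(c2coc(-c3ccc(OC)cc3OC)c(OC)c2=O)C1=O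
A11 | alternative 3 | 2-(2,4-dimethoxyphenyl)-5,8-dihydroxy-3,6,7-trimethoxy-4H-chromen-4-one | COc1ccc(-c2oc3c(O)c(OC)c(OC)c(O)c3c(=O)c2OC)c(OC)c1
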